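The readings are simulated for an exercise; the scatter is artificial.

The vessel holds two phases, and you asked for a quick number on this flask, so here is how I reckon it.

all flasks: substrate 41 mM

| flask | reagent in the second phase | protic impurity | remark | time | volume of the second phase over the first |
|---|---|---|---|---|---|
| teal | 330 mM | 41 mM | run made earlier |  |  |
| flask | 164 mM | 41.0 mM |  | 1.5 h | 2.0 |

teal run (percent of the substrate charged)

| time / min | target / % | crystals / % |
|---|---|---|
| 2.50 | 0 | 2 |
| 6.00 | 12 | 9 |
| 12.0 | 21 | 19 |
| 20.0 | 33 | 36 |
| 25.0 | 45 | 41 |

(scatter of a reading: 2 percentage points)

- the target and crystals together standing at 1.5 h, as a percentage of the substrate charged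
- concentration of target in solution at 1.5 h, in percent of saturation

- for target the crystals are counted in
- in the second phase: reagent in the second phase; everything else is in the first
- charges count per volume of the first phase; a concentration in a rate is the amount of a species over the volume of its own phase; every rate counts per litre of the first phase
- as a solid, counted per litre of solution: crystals
- the earlier runs hold the two phases in the same ratio of volumes as the flask asked about

The teal run reads 21% at 12.0 min and 45% at 25.0 min, a line within the scatter, although substrate is being used up. So I don't let substrate set the pace. I take the crossing of reagent out of the second phase as the rate-limiting step, with a flow proportional to the stock there, like a tank draining through a fixed orifice. Its emptying time constant τ is the stock over the flow, with the flow taken as summed teal readings over summed times: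

flow = 0.695 mM min⁻¹

τ = 330 mM / flow = 7.92 h

Counting each reagent delivered as one target, the flask gets:

y = (164 mM / 41 mM) × (1 − exp(−1.5 h/τ)) = 69.0%

That delivery is 28.3 mM, less than the 41 mM of substrate charged, so the substrate can take it. In the teal run crystals read 41% of a target reading of 45% at 25.0 min, so I put the solution of this flask close to 100% of saturation.

Your forecast, which says “I assume first order in reagent”, gives 57% and 103%, and my y stands above it.

The flask gives 70.6% and 103%.

    reagent in the reaction phase ⇌ reagent in the second phase, rate k1*([reagent in the reaction phase] - [reagent in the second phase]/K1) per volume of the first phase (partition coefficient = 7.30, kL = 0.0350 min⁻¹)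
    substrate + reagent in the reaction phase → target (k = 88.0 M⁻¹ min⁻¹)
    reagent in the reaction phase + target → over-reacted product (k = 46.0 M⁻¹ min⁻¹)
    crystals ⇌ target, rate k4*(cs4 - [target]) while solid is left; crystals form when [target] > cs4 (solubility = 0.640 mM, k = 14.0 min⁻¹)
    reagent in the reaction phase + protic impurity → quenched reagent (k = 2.20 M⁻¹ min⁻¹)

The flask is not at rest at 1.50 h: substrate stands at 28.3%, and reagent in the second phase at 80.9% of its charge, where τ gives 82.7%. For the neighbour read at 25 min, τ gives 20.5%, and that neighbour stands at 21.7%. Ten times the time changes the flask again: at 15.0 h, reagent in the second phase stands at 24.9% and protic impurity at 4.28% of their own charges, target and crystals together are down to 0.128% of the substrate charged, and over-reacted product holds 99.9% of it.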